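## Retrosynthetic overview

1. The strategy rests on ring A (C4a, C5, C6, C7, C8, C8a), a pentasubstituted phloroglucinol ring. Its three oxygens (ring oxygen O1 on C8a, 5-OH, 7-OH) must be told apart, and the prenyl-bearing C8 lies between C7 and C8a.
2. Last skeletal disconnection: the C2–O bond to ring B, made by addition–elimination of a ring B phenol on a 2-(methylsulfonyl)chromone. The 5-O-methyl, 7-O-silyl and 4'-O-methoxymethyl masks come off afterwards.
3. Ring C (O1–C2 and C2–C3) comes from an ortho-hydroxyacetophenone and CS2 through a ketene dithioacetal; the acetophenone comes from a salicylate ester.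
4. Ring A is cut to acyclic pieces by a Danheiser benzannulation of a diazoketone (from dimethyl acetylenedicarboxylate) with a prenyl silyl ynol ether. It forms C8–C8a, C6–C7 and C4a–C8a and leaves only the C8a hydroxyl free.
5. Ring order: ring A (step 6), ring C (step 8), then the separately made ring B (steps 10–12) is attached in step 13.

Key step: step 6

Remark: the Z geometry written for 2–5 is the one expected from anti addition in step 1; it is not carried into the target, because the two alkene carbons end as aromatic C4a and C5.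

## Route

Step 1
Reactants: 1 dimethyl acetylenedicarboxylate
Product: 2 dimethyl (Z)-2-methoxybut-2-enedioate
Conditions: MeOH (1.1 equiv), DABCO (10 mol %), CH2Cl2, 0 °C → rt
Reagents that add atoms: methanol, CO
Why: Amine-catalysed oxa-Michael addition of an alcohol to an acetylenic diester, whose anti course should place the methoxy group cis to the distal ester (Z, the two esters trans); no stereocentre is formed.

Step 2
Reactants: 2 dimethyl (Z)-2-methoxybut-2-enedioate
Product: 3 (Z)-2,4-dimethoxy-4-oxobut-2-enoic acid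
Conditions: LiOH·H2O (1.0 equiv), THF/H2O, 0 °C; then 1 M HCl to pH 2
Reagents that add atoms: lithium hydroxide, [Li+].[OH-]
Why: Regioselective mono-saponification: the C4 ester is a vinylogous carbonate deactivated by the β-methoxy group, so one equivalent of hydroxide at 0 °C should attack only the C1 ester on the methoxy-bearing carbon.

Step 3
Reactants: 3 (Z)-2,4-dimethoxy-4-oxobut-2-enoic acid
Product: 5 methyl (Z)-5-diazo-3-methoxy-4-oxopent-2-enoate, via acid chloride 4 (not isolated)
Conditions: (COCl)2, DMF (cat.), CH2Cl2, 0 °C → rt, evaporate; then CH2N2 (1.2 equiv), Et3N (1.1 equiv), Et2O, –20 → 0 °C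
Reagents that add atoms: diazomethane, C=[N+]=[N-]
Why: Acid chloride formation followed by C-acylation of diazomethane (diazoketone synthesis of the Arndt–Eistert type, with triethylamine as HCl scavenger, possible because 4 has no α-hydrogen); low temperature and near-stoichiometric diazomethane should keep dipolar cycloaddition to the donor-substituted alkene from competing.

Step 4
Reactants: 6 4-methylpent-3-enoic acid
Product: 7 ethyl 4-methylpent-3-enoate
Conditions: EtI, K2CO3, DMF, rt
Reagents that add atoms: iodoethane, CCI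
Why: SN2 O-alkylation of the carboxylate under non-acidic conditions, which avoids the acid-promoted lactonisation and double-bond migration of this β,γ-unsaturated acid.

Step 5
Reactants: 7 ethyl 4-methylpent-3-enoate
Product: 9 triisopropyl[(5-methylhex-4-en-1-yn-1-yl)oxy]silane, via lithium ynolate 8 (not isolated)
Conditions: CH2Br2, lithium 2,2,6,6-tetramethylpiperidide, THF, –78 °C; then 7; then n-BuLi, –78 → 0 °C; then TIPSOTf, –78 → 0 °C
Reagents that add atoms: dibromomethane, BrCBr; triisopropylsilyl trifluoromethanesulfonate, CC(C)[Si](OS(=O)(=O)C(F)(F)F)(C(C)C)C(C)C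
Why: Kowalski ester homologation: LiCHBr2 adds to the ester, bromine–lithium exchange on the dibromo enolate triggers a carbenoid 1,2-shift to ynolate 8, and the bulky silyl triflate then silylates on oxygen to give the silyl ynol ether.

Step 6
Reactants: 5 methyl (Z)-5-diazo-3-methoxy-4-oxopent-2-enoate; 9 triisopropyl[(5-methylhex-4-en-1-yn-1-yl)oxy]silane (1.3 equiv)
Product: 14 methyl 2-hydroxy-6-methoxy-3-(3-methylbut-2-en-1-yl)-4-[(triisopropylsilyl)oxy]benzoate, via vinylketene 10 (not isolated), via cyclobutenone 11 (not isolated), via dienylketene 12 (not isolated), via cyclohexadienone 13 (not isolated)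
Conditions: hν (254 nm, quartz), ClCH2CH2Cl, rt; then 80 °C
Reagents that add atoms: none
Why: Irradiation expels N2 from 5 and Wolff rearrangement (1,2-shift of the alkenyl group) gives vinylketene 10, which adds the electron-rich ynol ether 9 in a [2+2] cycloaddition to 4-alkenylcyclobutenone 11; on heating, 11 opens by 4π electrocyclic cleavage to dienylketene 12, which closes to dienone 13 and enolises to the phenol. The closest known reaction type is the Danheiser benzannulation in its photochemical Wolff variant with silyl ynol ethers, which gives resorcinol monosilyl ethers. Ring A is closed by a thermal 6π (disrotatory) electrocyclisation that joins the ketene carbon (C8a) to the ester-bearing alkene carbon (C4a), after C8–C8a and C6–C7 were made in the [2+2] step; aromatisation drives the sequence. No stereocentre remains, because the sp3 carbons of 11 and 13 are transient and become aromatic. The step needs regioselectivity in the [2+2] event and chemoselectivity for the alkyne over the trisubstituted alkene of the prenyl group: the polarised ynol ether bonds through its nucleophilic, prenyl-bearing carbon to the electrophilic ketene carbonyl carbon, so prenyl ends ortho and silyloxy meta to the new hydroxyl, and the unactivated alkene is far less reactive toward the ketene. The Z geometry of 5 keeps the ester trans to the ketene chain, so it points outward in the 6π closure.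

Step 7
Reactants: 14 methyl 2-hydroxy-6-methoxy-3-(3-methylbut-2-en-1-yl)-4-[(triisopropylsilyl)oxy]benzoate
Product: 16 1-[2-hydroxy-6-methoxy-3-(3-methylbut-2-en-1-yl)-4-[(triisopropylsilyl)oxy]phenyl]ethan-1-one, via silyl ketone 15 (not isolated)
Conditions: Me3SiCH2Li (3.5 equiv), THF/pentane, 0 °C → rt; then MeOH, rt
Reagents that add atoms: (trimethylsilyl)methyllithium, [Li]C[Si](C)(C)C
Why: Methyl ketone synthesis from an ester with (trimethylsilyl)methyllithium: after one addition the α-silyl ketone 15 is at once deprotonated to an enolate that cannot add a second equivalent, and methanol then cleaves the C–Si bond, while the bulky reagent should leave the aryl silyl ether alone.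

Step 8
Reactants: 16 1-[2-hydroxy-6-methoxy-3-(3-methylbut-2-en-1-yl)-4-[(triisopropylsilyl)oxy]phenyl]ethan-1-one
Product: 18 5-methoxy-8-(3-methylbut-2-en-1-yl)-2-(methylsulfanyl)-7-[(triisopropylsilyl)oxy]-4H-chromen-4-one, via dithioacetal 17 (not isolated)
Conditions: NaH (3.2 equiv), THF/DMF, 0 °C; CS2, 0 °C → rt; MeI (2.0 equiv), 0 °C → rt; then 60 °C
Reagents that add atoms: carbon disulfide, S=C=S; iodomethane, CI
Why: Ketone enolate addition to CS2 and double S-methylation give α-oxo ketene dithioacetal 17, whose neighbouring phenoxide closes ring C by conjugate addition–elimination (6-endo-trig, loss of methanethiolate), the standard route to 2-(methylsulfanyl)chromones.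

Step 9
Reactants: 18 5-methoxy-8-(3-methylbut-2-en-1-yl)-2-(methylsulfanyl)-7-[(triisopropylsilyl)oxy]-4H-chromen-4-one
Product: 19 2-(methanesulfonyl)-5-methoxy-8-(3-methylbut-2-en-1-yl)-7-[(triisopropylsilyl)oxy]-4H-chromen-4-one
Conditions: H2O2 (30% aq., 5 equiv), (NH4)6Mo7O24·4H2O (10 mol %), EtOH/THF, 0 °C → rt
Reagents that add atoms: hydrogen peroxide, OO
Why: Molybdate-catalysed peroxide oxidation of a sulfide to the sulfone, a reagent system that is selective for sulfur in the presence of isolated trisubstituted alkenes, so the prenyl group should survive.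

Step 10
Reactants: 20 4-[(tert-butyldimethylsilyl)oxy]phenol
Product: 21 tert-butyl[4-(methoxymethoxy)phenoxy]dimethylsilane
Conditions: MOMCl, iPr2NEt, CH2Cl2, 0 °C → rt
Reagents that add atoms: chloromethyl methyl ether, COCCl
Why: Williamson-type O-alkylation of the free phenol with chloromethyl methyl ether; the silyl ether is inert to the amine base.

Step 11
Reactants: 21 tert-butyl[4-(methoxymethoxy)phenoxy]dimethylsilane
Product: 23 tert-butyl[4-(methoxymethoxy)-3-(3-methylbut-2-en-1-yl)phenoxy]dimethylsilane, via aryllithium 22 (not isolated)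
Conditions: sec-BuLi, TMEDA, THF, –78 °C; then CuI (10 mol %), prenyl bromide, –78 °C → rt
Reagents that add atoms: 1-bromo-3-methylbut-2-ene, CC(C)=CCBr
Why: Directed ortho-metalation: the methoxymethoxy group binds the lithium base and directs deprotonation to its own ortho position (the bulky silyloxy group directs poorly), and CuI-mediated allylic substitution of prenyl bromide at its primary carbon then gives the linear prenyl arene.

Step 12
Reactants: 23 tert-butyl[4-(methoxymethoxy)-3-(3-methylbut-2-en-1-yl)phenoxy]dimethylsilane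
Product: 24 4-(methoxymethoxy)-3-(3-methylbut-2-en-1-yl)phenol
Conditions: TBAF (1.05 equiv), THF, 0 °C
Reagents that add atoms: none
Why: Fluoride-induced cleavage of the aryl silyl ether, to which the methoxymethyl acetal and the alkene are inert.

Step 13
Reactants: 19 2-(methanesulfonyl)-5-methoxy-8-(3-methylbut-2-en-1-yl)-7-[(triisopropylsilyl)oxy]-4H-chromen-4-one; 24 4-(methoxymethoxy)-3-(3-methylbut-2-en-1-yl)phenol
Product: 25 5-methoxy-2-[4-(methoxymethoxy)-3-(3-methylbut-2-en-1-yl)phenoxy]-8-(3-methylbut-2-en-1-yl)-7-[(triisopropylsilyl)oxy]-4H-chromen-4-one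
Conditions: 24, NaH (1.05 equiv), THF, 0 °C; then 19, 0 °C → rt
Reagents that add atoms: none
Why: Addition–elimination at C2 of the chromone (vinylogous acyl substitution): the phenoxide adds to the sulfonyl-bearing β-carbon of the enone and methanesulfinate leaves, the established way from 2-sulfonylchromones to 2-aryloxychromones; stoichiometric phenoxide in THF at low temperature should spare the 7-silyl ether.

Step 14
Reactants: 25 5-methoxy-2-[4-(methoxymethoxy)-3-(3-methylbut-2-en-1-yl)phenoxy]-8-(3-methylbut-2-en-1-yl)-7-[(triisopropylsilyl)oxy]-4H-chromen-4-one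
Product: 26 5-hydroxy-2-[4-(methoxymethoxy)-3-(3-methylbut-2-en-1-yl)phenoxy]-8-(3-methylbut-2-en-1-yl)-7-[(triisopropylsilyl)oxy]-4H-chromen-4-one
Conditions: MgI2·OEt2 (3 equiv), toluene, 70 °C; aqueous work-up
Reagents that add atoms: none
Why: Chelation-assisted peri demethylation: magnesium bound between the C4 carbonyl oxygen and the 5-methoxy oxygen activates that methyl group alone for SN2 attack by iodide, and the absence of protic acid should keep the prenyl groups intact.

Step 15
Reactants: 26 5-hydroxy-2-[4-(methoxymethoxy)-3-(3-methylbut-2-en-1-yl)phenoxy]-8-(3-methylbut-2-en-1-yl)-7-[(triisopropylsilyl)oxy]-4H-chromen-4-one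
Product: 28 Epimedonin J, 5,7-dihydroxy-2-[4-hydroxy-3-(3-methylbut-2-en-1-yl)phenoxy]-8-(3-methylbut-2-en-1-yl)-4H-chromen-4-one, via phenol 27 (not isolated)
Conditions: TBAF (1.1 equiv), THF, 0 °C; evaporate; then 3 M aq. HCl/MeOH, 40 °C
Reagents that add atoms: none
Why: Fluoride desilylation of the 7-silyl ether followed by acid-catalysed transacetalisation of the methoxymethyl ether to methanol; the mild temperature is chosen to keep the prenyl chains from cyclising onto the neighbouring phenols.

## Compound list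

1 | dimethyl acetylenedicarboxylate | COC(=O)C#CC(=O)OC | starting material
2 | dimethyl (Z)-2-methoxybut-2-enedioate | COC(=O)/C=C(\OC)C(=O)OC | intermediate
3 | (Z)-2,4-dimethoxy-4-oxobut-2-enoic acid | COC(=O)/C=C(\OC)C(=O)O | intermediate
4 | methyl (Z)-4-chloro-3-methoxy-4-oxobut-2-enoate | COC(=O)/C=C(\OC)C(Cl)=O | intermediate (not isolated)
5 | methyl (Z)-5-diazo-3-methoxy-4-oxopent-2-enoate | COC(=O)/C=C(\OC)C(=O)C=[N+]=[N-] | intermediate
6 | 4-methylpent-3-enoic acid | CC(C)=CCC(=O)O | starting material
7 | ethyl 4-methylpent-3-enoate | CCOC(=O)CC=C(C)C | intermediate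
8 | lithium 5-methylhex-4-en-1-yn-1-olate | CC(C)=CCC#C[O-].[Li+] | intermediate (not isolated)
9 | triisopropyl[(5-methylhex-4-en-1-yn-1-yl)oxy]silane | CC(C)=CCC#CO[Si](C(C)C)(C(C)C)C(C)C | intermediate
10 | methyl (2Z)-3-methoxy-5-oxopenta-2,4-dienoate | COC(=O)/C=C(\OC)C=C=O | intermediate (not isolated)
11 | methyl (2Z)-3-methoxy-3-[3-(3-methylbut-2-en-1-yl)-4-oxo-2-[(triisopropylsilyl)oxy]cyclobut-2-en-1-yl]prop-2-enoate (racemic) | COC(=O)/C=C(\OC)C1C(=O)C(CC=C(C)C)=C1O[Si](C(C)C)(C(C)C)C(C)C | intermediate (not isolated)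
12 | methyl (2Z,4E)-3-methoxy-6-(3-methylbut-2-en-1-yl)-7-oxo-5-[(triisopropylsilyl)oxy]hepta-2,4,6-trienoate | O=C=C(CC=C(C)C)/C(O[Si](C(C)C)(C(C)C)C(C)C)=C\C(OC)=C\C(=O)OC | intermediate (not isolated)
13 | methyl 6-methoxy-3-(3-methylbut-2-en-1-yl)-2-oxo-4-[(triisopropylsilyl)oxy]cyclohexa-3,5-diene-1-carboxylate (racemic) | COC(=O)C1C(=O)C(CC=C(C)C)=C(O[Si](C(C)C)(C(C)C)C(C)C)C=C1OC | intermediate (not isolated)
14 | methyl 2-hydroxy-6-methoxy-3-(3-methylbut-2-en-1-yl)-4-[(triisopropylsilyl)oxy]benzoate | COC(=O)c1c(O)c(CC=C(C)C)c(O[Si](C(C)C)(C(C)C)C(C)C)cc1OC | intermediate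
15 | 1-[2-hydroxy-6-methoxy-3-(3-methylbut-2-en-1-yl)-4-[(triisopropylsilyl)oxy]phenyl]-2-(trimethylsilyl)ethan-1-one | C[Si](C)(C)CC(=O)c1c(O)c(CC=C(C)C)c(O[Si](C(C)C)(C(C)C)C(C)C)cc1OC | intermediate (not isolated)
16 | 1-[2-hydroxy-6-methoxy-3-(3-methylbut-2-en-1-yl)-4-[(triisopropylsilyl)oxy]phenyl]ethan-1-one | CC(=O)c1c(O)c(CC=C(C)C)c(O[Si](C(C)C)(C(C)C)C(C)C)cc1OC | intermediate
17 | 1-[2-hydroxy-6-methoxy-3-(3-methylbut-2-en-1-yl)-4-[(triisopropylsilyl)oxy]phenyl]-3,3-bis(methylsulfanyl)prop-2-en-1-one | CSC(SC)=CC(=O)c1c(O)c(CC=C(C)C)c(O[Si](C(C)C)(C(C)C)C(C)C)cc1OC | intermediate (not isolated)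
18 | 5-methoxy-8-(3-methylbut-2-en-1-yl)-2-(methylsulfanyl)-7-[(triisopropylsilyl)oxy]-4H-chromen-4-one | CSc1cc(=O)c2c(OC)cc(O[Si](C(C)C)(C(C)C)C(C)C)c(CC=C(C)C)c2o1 | intermediate
19 | 2-(methanesulfonyl)-5-methoxy-8-(3-methylbut-2-en-1-yl)-7-[(triisopropylsilyl)oxy]-4H-chromen-4-one | CS(=O)(=O)c1cc(=O)c2c(OC)cc(O[Si](C(C)C)(C(C)C)C(C)C)c(CC=C(C)C)c2o1 | intermediate
20 | 4-[(tert-butyldimethylsilyl)oxy]phenol | CC(C)(C)[Si](C)(C)Oc1ccc(O)cc1 | starting material
21 | tert-butyl[4-(methoxymethoxy)phenoxy]dimethylsilane | COCOc1ccc(O[Si](C)(C)C(C)(C)C)cc1 | intermediate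
22 | [5-[(tert-butyldimethylsilyl)oxy]-2-(methoxymethoxy)phenyl]lithium | [Li]c1cc(O[Si](C)(C)C(C)(C)C)ccc1OCOC | intermediate (not isolated)
23 | tert-butyl[4-(methoxymethoxy)-3-(3-methylbut-2-en-1-yl)phenoxy]dimethylsilane | COCOc1ccc(O[Si](C)(C)C(C)(C)C)cc1CC=C(C)C | intermediate
24 | 4-(methoxymethoxy)-3-(3-methylbut-2-en-1-yl)phenol | COCOc1ccc(O)cc1CC=C(C)C | intermediate
25 | 5-methoxy-2-[4-(methoxymethoxy)-3-(3-methylbut-2-en-1-yl)phenoxy]-8-(3-methylbut-2-en-1-yl)-7-[(triisopropylsilyl)oxy]-4H-chromen-4-one | COCOc1ccc(Oc2cc(=O)c3c(OC)cc(O[Si](C(C)C)(C(C)C)C(C)C)c(CC=C(C)C)c3o2)cc1CC=C(C)C | intermediate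
26 | 5-hydroxy-2-[4-(methoxymethoxy)-3-(3-methylbut-2-en-1-yl)phenoxy]-8-(3-methylbut-2-en-1-yl)-7-[(triisopropylsilyl)oxy]-4H-chromen-4-one | COCOc1ccc(Oc2cc(=O)c3c(O)cc(O[Si](C(C)C)(C(C)C)C(C)C)c(CC=C(C)C)c3o2)cc1CC=C(C)C | intermediate
27 | 5,7-dihydroxy-2-[4-(methoxymethoxy)-3-(3-methylbut-2-en-1-yl)phenoxy]-8-(3-methylbut-2-en-1-yl)-4H-chromen-4-one | COCOc1ccc(Oc2cc(=O)c3c(O)cc(O)c(CC=C(C)C)c3o2)cc1CC=C(C)C | intermediate (not isolated)
28 | Epimedonin J, 5,7-dihydroxy-2-[4-hydroxy-3-(3-methylbut-2-en-1-yl)phenoxy]-8-(3-methylbut-2-en-1-yl)-4H-chromen-4-one | CC(C)=CCc1cc(Oc2cc(=O)c3c(O)cc(O)c(CC=C(C)C)c3o2)ccc1O | target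

## Step count and risks

Total step count: 15. Longest linear sequence: 10 steps (steps 1, 2, 3, 6, 7, 8, 9, 13, 14, 15).

Steps most likely to fail:

**Step 6 (key step).** The photogenerated vinylketene may dimerise, or the chromophores that build up may be degraded by light, before the ketene is captured by the ynol ether. Prolonged irradiation may also isomerise the enol ether alkene.
Fallback: it sets out from siloxyalkyne 9 and comes back to the route at dienone 13 and thus at salicylate 14. The ketene is made thermally, without diazo compound or light.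
- Commercial dimethyl 3-oxopentanedioate with trimethyl orthoformate and catalytic H2SO4 in MeOH should give dimethyl (E)-3-methoxypent-2-enedioate F1.
- One equivalent of LiOH should hydrolyse its non-conjugated ester to (E)-3,5-dimethoxy-5-oxopent-3-enoic acid F2.
- Oxalyl chloride should convert this into methyl (E)-5-chloro-3-methoxy-5-oxopent-2-enoate F3.
- Slow addition of Et3N to F3 and 9 in toluene at rt should dehydrochlorinate F3 to methyl (E)-3-methoxy-5-oxopenta-2,4-dienoate F4, the geometric isomer of 10.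
- Capture of F4 by 9 in the same [2+2] sense should give methyl (2E)-3-methoxy-3-[3-(3-methylbut-2-en-1-yl)-4-oxo-2-[(triisopropylsilyl)oxy]cyclobut-2-en-1-yl]prop-2-enoate F5.
- Heating at 80–110 °C should open F5 to methyl (2E,4E)-3-methoxy-6-(3-methylbut-2-en-1-yl)-7-oxo-5-[(triisopropylsilyl)oxy]hepta-2,4,6-trienoate F6, which closes to 13 and enolises to 14.
- In this series the ester lies on the inner side of the triene, which should only slow the 6π closure, since the geometry is erased on aromatisation.

**Step 7.** Addition may stall at an ester flanked by a lithium phenoxide and a methoxy group, and forcing it may cost the aryl silyl ether or give over-addition.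
Fallback: it sets out from 14 and comes back at 16.
- SN2 dealkylation of the methyl ester with LiI in pyridine at reflux should give 2-hydroxy-6-methoxy-3-(3-methylbut-2-en-1-yl)-4-[(triisopropylsilyl)oxy]benzoic acid F7.
- MeLi (4 equiv, THF, 0 °C → rt) should add once to the lithium carboxylate; the geminal dialkoxide cannot collapse before work-up, which rules out a second addition and releases 16.

**Step 14.** Ether cleavage may be incomplete or unselective: the methoxymethyl group may be lost to the Lewis acid, or the 2-aryloxy group may be attacked on prolonged heating.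
Fallback: it sets out from 18 and comes back at 26. The demethylation is moved ahead of the coupling, where no ring B, acetal or aryloxy group is present.
- BCl3 (CH2Cl2, –78 °C), again directed by the C4 carbonyl chelate, should give 5-hydroxy-8-(3-methylbut-2-en-1-yl)-2-(methylsulfanyl)-7-[(triisopropylsilyl)oxy]-4H-chromen-4-one F8.
- Oxidation with H2O2 and (NH4)6Mo7O24 as in step 9 should give 5-hydroxy-2-(methanesulfonyl)-8-(3-methylbut-2-en-1-yl)-7-[(triisopropylsilyl)oxy]-4H-chromen-4-one F9.
- Coupling of F9 with 24 (NaH, 2.1 equiv, THF, 0 °C → rt) should give 26 directly.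

## Further compounds

F1 | step 6 | dimethyl (E)-3-methoxypent-2-enedioate | COC(=O)/C=C(/OC)CC(=O)OC
F2 | step 6 | (E)-3,5-dimethoxy-5-oxopent-3-enoic acid | COC(=O)/C=C(/OC)CC(=O)O
F3 | step 6 | methyl (E)-5-chloro-3-methoxy-5-oxopent-2-enoate | COC(=O)/C=C(/OC)CC(Cl)=O
F4 | step 6 | methyl (E)-3-methoxy-5-oxopenta-2,4-dienoate | COC(=O)/C=C(/OC)C=C=O
F5 | step 6 | methyl (2E)-3-methoxy-3-[3-(3-methylbut-2-en-1-yl)-4-oxo-2-[(triisopropylsilyl)oxy]cyclobut-2-en-1-yl]prop-2-enoate | COC(=O)/C=C(/OC)C1C(=O)C(CC=C(C)C)=C1O[Si](C(C)C)(C(C)C)C(C)C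
F6 | step 6 | methyl (2E,4E)-3-methoxy-6-(3-methylbut-2-en-1-yl)-7-oxo-5-[(triisopropylsilyl)oxy]hepta-2,4,6-trienoate | O=C=C(CC=C(C)C)/C(O[Si](C(C)C)(C(C)C)C(C)C)=C\C(OC)=C/C(=O)OC
F7 | step 7 | 2-hydroxy-6-methoxy-3-(3-methylbut-2-en-1-yl)-4-[(triisopropylsilyl)oxy]benzoic acid | COc1cc(O[Si](C(C)C)(C(C)C)C(C)C)c(CC=C(C)C)c(O)c1C(=O)O
F8 | step 14 | 5-hydroxy-8-(3-methylbut-2-en-1-yl)-2-(methylsulfanyl)-7-[(triisopropylsilyl)oxy]-4H-chromen-4-one | CSc1cc(=O)c2c(O)cc(O[Si](C(C)C)(C(C)C)C(C)C)c(CC=C(C)C)c2o1
F9 | step 14 | 5-hydroxy-2-(methanesulfonyl)-8-(3-methylbut-2-en-1-yl)-7-[(triisopropylsilyl)oxy]-4H-chromen-4-one | CS(=O)(=O)c1cc(=O)c2c(O)cc(O[Si](C(C)C)(C(C)C)C(C)C)c(CC=C(C)C)c2o1
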